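The blue run and the amber run held reagent, free catalyst and impurity at the same charges and changed the starting material.

| flask | starting material | reagent | free catalyst | impurity | remark |
|---|---|---|---|---|---|
| blue | 6.7 mM | 15 mM | 100 µM | 19 µM | run made earlier |
| amber | 15 mM | 15 mM | 100 µM | 19 µM | run made earlier |
| flask | 10 mM | 15.0 mM | 100 µM | 19 µM |  |

| blue: time / min | blue: product / % | amber: time / min | amber: product / % |
|---|---|---|---|
| 1.33 | 62.2 | 1.00 | 25.8 |
| 2.00 | 82.1 | 3.00 | 63.6 |
| 3.00 | 96.7 | 5.00 | 83.6 |
| 5.00 | 99.5 | 8.00 | 94.2 |
| 8.00 | 100.0 | 10.0 | 97.0 |
| 12.0 | 100.6 | 15.0 | 98.3 |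
| 20.0 | 100.3 | 20.0 | 99.2 |

(readings scatter by 0.3 percentage points)

- apparent order in free catalyst when 50% of the starting material are converted (percent change of the rate of making product for one percent more free catalyst charged)

- what was read earlier has a scatter of 0.3 percentage points, one standard deviation
- no earlier run changes the charge of free catalyst; that part of a forecast is a guess

So the two runs showed how the rate follows starting material. But c(free catalyst) stood at 100 µM in both, so I could read no catalyst order from them. I had to reason it from the charge.

The charge held one clue: c(impurity) was 19 µM against c(free catalyst) of 100 µM. Suppose each impurity takes one free catalyst, and takes it early. Then the working catalyst is the charge minus c(impurity). A rate proportional to that difference rises faster than the charge. The titration order is the charge of free catalyst over that difference, 1.23. Time drops out of it. I committed to that figure.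

The forecast took 1.1, lower than my figure, and said “No run varied the catalyst, so this is a guess”.

The flask gave 1.2 at 50% conversion, against my titration order of 1.23.

    reagent + free catalyst ⇌ catalyst intermediate A (K = 203 L mol⁻¹, k = 155 L mol⁻¹ s⁻¹)
    starting material + catalyst intermediate A ⇌ catalyst intermediate B (K = 303 L mol⁻¹, k = 3140 L mol⁻¹ s⁻¹)
    catalyst intermediate B ⇌ catalyst intermediate C (K = 66.8, k = 3.23 s⁻¹)
    catalyst intermediate C → free catalyst + product (k = 3.23 s⁻¹)
    free catalyst + impurity → spent catalyst (k = 9920 L mol⁻¹ s⁻¹)

Taking free catalyst at the 38.0% of the catalyst charged that the flask showed at 1.50 min, as an estimate for the earlier seconds too, the capture constant 9920 L mol⁻¹ s⁻¹ gives the impurity a half-life of about 1.84 s, far shorter than the 1.44 min the flask took to reach 50% conversion. At 1.50 min the impurity stood at 0% of its charge and spent catalyst at 19.0% of the catalyst charged.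

The data are calculated with constants of no real substance; the scatter is artificial.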